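## Retrosynthetic overview

- Late stage: angeloylation of 8-OH, α-methylenation of the cis-fused γ-lactone (ring C), removal of the silyl ethers.
- Ring C and C6 come from Felkin-type 1,2-reduction of a macrocyclic Z-enone followed by lactonisation. Ring B (nine-membered oxacycle) comes from Ni/Cr closure of C5–C6 between a Z-vinyl iodide and an aldehyde.
- C7–C8 (both centres) come from a D-proline anti cross-aldol of a tetrahydrofuranyl acetaldehyde with methyl 4-oxobutanoate.
- Ring A (2,5-trans tetrahydrofuran, tertiary ether C10) comes from oxidative ring contraction of a 5-methyl-4-silyloxy-dihydropyran (1,2-shift of the ring oxygen, C9→C10), then one-carbon homologation.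
- The dihydropyran comes from an asymmetric hetero-Diels–Alder reaction of (Z)-3-iodo-2-methylacrolein with a methyl-substituted Danishefsky diene. Ring order: pyran → ring A → ring B → ring C.

Assumption: the SMILES is read literally in germacrane numbering, (1S,3S,6S,7R,8R,10R), meaning C4 and C9 trans across the tetrahydrofuran, 1-OH cis to C14 and C4, lactone cis-fused, O6/O8 syn and both anti to C11; (E)-4-methoxy-3-methylbut-3-en-2-one is taken as a purchasable catalogue compound.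

## Route

Step 1
Reactants: 1 prop-2-yn-1-ol
Product: 3 (Z)-3-iodo-2-methylprop-2-en-1-ol, via chelated alkenylmagnesium alkoxide 2 (not isolated)
Conditions: MeMgBr (3 equiv), CuI (10 mol %), THF, −10 °C → rt; then I2, −10 °C
Reagents that add atoms: methylmagnesium bromide C[Mg]Br; iodine II
Why: Alkoxide-directed, CuI-catalysed anti-carbomagnesiation holds Mg cis to CH2O in a five-membered chelate, so iodinolysis gives only the Z vinyl iodide that later becomes the ring-cis C4=C5 alkene.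

Step 2
Reactants: 3 (Z)-3-iodo-2-methylprop-2-en-1-ol
Product: 4 (Z)-3-iodo-2-methylprop-2-enal
Conditions: MnO2 (15 equiv), CH2Cl2, 0 °C → rt, dark; used at once
Reagents that add atoms: none
Why: Neutral heterogeneous allylic alcohol oxidation with MnO2 gives the enal without Z→E isomerisation.

Step 3
Reactants: 5 (E)-4-methoxy-3-methylbut-3-en-2-one
Product: 6 (E)-1-methoxy-2-methyl-3-(trimethylsilyloxy)buta-1,3-diene
Conditions: Me3SiOTf, Et3N, Et2O, 0 °C
Reagents that add atoms: trimethylsilyl triflate C[Si](C)(C)OS(=O)(=O)C(F)(F)F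
Why: Soft enolisation and O-silylation of the methyl ketone gives the Danishefsky-type diene that carries the future C14 methyl.

Step 4
Reactants: 4 (Z)-3-iodo-2-methylprop-2-enal; 6 (E)-1-methoxy-2-methyl-3-(trimethylsilyloxy)buta-1,3-diene
Product: 8 (S)-2-[(Z)-1-iodoprop-1-en-2-yl]-5-methyl-2,3-dihydro-4H-pyran-4-one, via silylated Mukaiyama aldol adduct 7 (not isolated)
Conditions: Ti(OiPr)4 (10 mol %), (S)-BINOL (20 mol %), 4 Å MS, Et2O, −20 °C; then TFA, CH2Cl2, 0 °C
Reagents that add atoms: none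
Why: In this formal hetero-Diels–Alder reaction (Ti–BINOL Mukaiyama aldol, then acid oxa-Michael/loss of MeOH), the (S)-BINOL complex shields one aldehyde face and sets C3 as S.

Step 5
Reactants: 8 (S)-2-[(Z)-1-iodoprop-1-en-2-yl]-5-methyl-2,3-dihydro-4H-pyran-4-one
Product: 9 (2S,4S)-2-[(Z)-1-iodoprop-1-en-2-yl]-5-methyl-3,4-dihydro-2H-pyran-4-ol
Conditions: NaBH4, CeCl3·7H2O, MeOH, −78 → −40 °C
Reagents that add atoms: none
Why: In this Luche 1,2-reduction, axial hydride attack on the half-chair with the equatorial alkenyl group gives the equatorial alcohol, which sets C1 cis to the C3 substituent.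

Step 6
Reactants: 9 (2S,4S)-2-[(Z)-1-iodoprop-1-en-2-yl]-5-methyl-3,4-dihydro-2H-pyran-4-ol
Product: 10 (2S,4S)-4-(tert-butyldimethylsilyloxy)-2-[(Z)-1-iodoprop-1-en-2-yl]-5-methyl-3,4-dihydro-2H-pyran
Conditions: TBSCl, imidazole, DMF, 0 °C → rt
Reagents that add atoms: tert-butyldimethylsilyl chloride CC(C)(C)[Si](C)(C)Cl
Why: Standard silylation blocks oxidation of the allylic alcohol in step 7 and adds a large group that directs the facial attack there.

Step 7
Reactants: 10 (2S,4S)-4-(tert-butyldimethylsilyloxy)-2-[(Z)-1-iodoprop-1-en-2-yl]-5-methyl-3,4-dihydro-2H-pyran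
Product: 12 (2S,3S,5S)-3-(tert-butyldimethylsilyloxy)-5-[(Z)-1-iodoprop-1-en-2-yl]-2-methyltetrahydrofuran-2-carbaldehyde, via C10 aryliodane lactol adduct 11 (not isolated)
Conditions: PhI(OH)OTs (1.1 equiv), 2,6-di-tert-butylpyridine (1.5 equiv), MeCN, −30 → 0 °C
Reagents that add atoms: [hydroxy(tosyloxy)iodo]benzene OI(OS(=O)(=O)c1ccc(C)cc1)c1ccccc1
Why: Proposed new method: oxidative ring contraction of a 2-C-methyl-glycal-type enol ether by a trivalent-iodine electrophile, in which PhI(OH)OTs adds to the nucleophilic carbon C10 on the face opposite the C1 silyloxy and C3 alkenyl groups while its hydroxide caps C9, the equatorial C10–I bond of the resulting chair lies antiperiplanar to the C9–O ring bond, and the ring oxygen therefore migrates from C9 to C10 with inversion as PhI leaves and the C9 hemiacetal collapses to the aldehyde, which forms ring A and sets C10 (CHO trans to 1-OTBS and to C4, methyl cis), with the C10 methyl also blocking the proton loss that diverts C2-H glycals to enones; the closest known reaction type is the Tl(NO3)3- or PhI(OH)OTs-induced contraction of C2-unsubstituted glycals to 2,5-anhydroaldoses (and the HNO2 deamination of glucosamine to 2,5-anhydromannose), not yet shown for a trisubstituted enol ether that must deliver a fully substituted carbon.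

Step 8
Reactants: 12 (2S,3S,5S)-3-(tert-butyldimethylsilyloxy)-5-[(Z)-1-iodoprop-1-en-2-yl]-2-methyltetrahydrofuran-2-carbaldehyde
Product: 14 2-{(2R,3S,5S)-3-(tert-butyldimethylsilyloxy)-5-[(Z)-1-iodoprop-1-en-2-yl]-2-methyltetrahydrofuran-2-yl}acetaldehyde, via methyl enol ether 13 (not isolated)
Conditions: Ph3P(CH2OMe)Cl, KN(SiMe3)2, THF, −78 → 0 °C; then 1 M HCl (aq), 0 °C → rt
Reagents that add atoms: (methoxymethyl)triphenylphosphonium chloride COC[P+](c1ccccc1)(c1ccccc1)c1ccccc1.[Cl-]; water O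
Why: Wittig methoxymethylenation of the non-enolisable aldehyde and enol ether hydrolysis in the same flask turn C9 into CH2 and add C8 as the aldehyde without touching a stereocentre.

Step 9
Reactants: 14 2-{(2R,3S,5S)-3-(tert-butyldimethylsilyloxy)-5-[(Z)-1-iodoprop-1-en-2-yl]-2-methyltetrahydrofuran-2-yl}acetaldehyde; 15 methyl 4-oxobutanoate
Product: 17 methyl (3R,4R)-3-formyl-4-(triethylsilyloxy)-5-{(2R,3S,5S)-3-(tert-butyldimethylsilyloxy)-5-[(Z)-1-iodoprop-1-en-2-yl]-2-methyltetrahydrofuran-2-yl}pentanoate, via beta-hydroxy aldehyde 16 (not isolated)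
Conditions: D-proline (30 mol %), DMF, 4 °C, 15 (3 equiv) by syringe pump; then imidazole, TESCl, 0 °C
Reagents that add atoms: chlorotriethylsilane CC[Si](CC)(CC)Cl
Why: In this enamine-catalysed direct cross-aldol the unhindered aldehyde 15 is the donor and the neopentyl-type aldehyde 14 the acceptor, the acid-organised chair of D-proline gives the anti aldol and sets C7 (R) and C8 (R), matched with 1,3-anti induction from the C10 ether, and silylation in the same flask stops retro-aldol and premature lactonisation.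

Step 10
Reactants: 17 methyl (3R,4R)-3-formyl-4-(triethylsilyloxy)-5-{(2R,3S,5S)-3-(tert-butyldimethylsilyloxy)-5-[(Z)-1-iodoprop-1-en-2-yl]-2-methyltetrahydrofuran-2-yl}pentanoate
Product: 18 ring A/B bicyclic allylic alcohol (C5–C6 closed, 4Z, 6-OH epimers, 1-OTBS, 8-OTES, CH2CO2Me on C7; C1, C3, C7, C8, C10 as in the target)
Conditions: CrCl2 (10 equiv), NiCl2 (2 mol %), DMSO/THF 3:1, 2 mM, rt
Reagents that add atoms: none
Why: In this Nozaki–Hiyama–Kishi macrocyclisation, zerovalent nickel inserts into the C–I bond with retention of the Z geometry and the alkenyl species on trivalent chromium adds irreversibly and chemoselectively to the aldehyde; the new C6 carbinol need not be controlled because step 11 erases it.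

Step 11
Reactants: 18 ring A/B bicyclic allylic alcohol
Product: 19 ring A/B bicyclic Z-enone (C6 ketone, 1-OTBS, 8-OTES, CH2CO2Me on C7)
Conditions: Dess–Martin periodinane, CH2Cl2, 0 °C → rt
Reagents that add atoms: none
Why: Mild Dess–Martin oxidation converges both C6 epimers to one enone without epimerising C7 or eliminating the 8-silyloxy group.

Step 12
Reactants: 19 ring A/B bicyclic Z-enone
Product: 21 tricyclic cis-fused γ-lactone (6,12-olide, C11 = CH2, 1-OTBS, 8-OTES), via 6S hydroxy ester 20 (not isolated)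
Conditions: NaBH4, CeCl3·7H2O, MeOH, −78 °C → rt
Reagents that add atoms: none
Why: In this Luche 1,2-reduction under Felkin–Anh control, the C8 branch stands perpendicular to the carbonyl (C5–C6–C7–C8 about 90°, as the ring allows), hydride enters anti to it on the outer face and sets C6 (S), and the alkoxide then closes onto the methyl ester to give the cis-fused ring C.

Step 13
Reactants: 21 tricyclic cis-fused γ-lactone
Product: 24 α-methylene-γ-lactone (1-OTBS, 8-OTES), via Mannich base 22 (not isolated), via trimethylammonium iodide 23 (not isolated)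
Conditions: LiN(iPr)2 (1.3 equiv), THF, −78 °C; Me2N=CH2 I, −78 → 0 °C; MeI (excess), rt; aq NaHCO3
Reagents that add atoms: N,N-dimethylmethyleneiminium iodide C[N+](C)=C.[I-]
Why: Eschenmoser methylenation (lactone enolate Mannich reaction, quaternisation, E1cB loss of NMe3) is run while both hydroxyls are silyl ethers and no angelate is present, so only C11 is deprotonated.

Step 14
Reactants: 24 α-methylene-γ-lactone (1-OTBS, 8-OTES)
Product: 25 8-hydroxy α-methylene-γ-lactone (1-OTBS)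
Conditions: PPTS (0.2 equiv), MeOH/CH2Cl2 1:1, 0 °C
Reagents that add atoms: none
Why: Acid methanolysis removes the triethylsilyl ether much faster than the hindered TBS ether next to the fully substituted C10.

Step 15
Reactants: 25 8-hydroxy α-methylene-γ-lactone (1-OTBS); 26 angelic acid [(Z)-2-methylbut-2-enoic acid]
Product: 28 1-O-TBS ether of the target, via mixed angelic 2,4,6-trichlorobenzoic anhydride 27 (not isolated)
Conditions: 26, 2,4,6-trichlorobenzoyl chloride, Et3N, toluene, rt; then 25, 80 °C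
Reagents that add atoms: none
Why: Yamaguchi-type mixed-anhydride esterification without a nucleophilic catalyst acylates the only free hydroxyl (C8, retention) and avoids angelate-to-tiglate isomerisation.

Step 16
Reactants: 28 1-O-TBS ether of the target
Product: 29 target CNP0213894.2
Conditions: HF·pyridine, pyridine, THF, 0 °C → rt
Reagents that add atoms: none
Why: Buffered fluoride desilylation frees 1-OH without base, so the α-methylene lactone and the angelate survive and no acyl migration occurs.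

## Compound list

1 | prop-2-yn-1-ol | C#CCO | starting material
2 | chelated (Z)-alkenylmagnesium alkoxide (4-methyl-2,5-dihydro-1,2-oxamagnesole) | CC1=C[Mg]OC1 | intermediate
3 | (Z)-3-iodo-2-methylprop-2-en-1-ol | I/C=C(/C)CO | intermediate
4 | (Z)-3-iodo-2-methylprop-2-enal | I/C=C(/C)C=O | intermediate
5 | (E)-4-methoxy-3-methylbut-3-en-2-one | CO/C=C(\C)C(C)=O | starting material
6 | (E)-1-methoxy-2-methyl-3-(trimethylsilyloxy)buta-1,3-diene | CO/C=C(\C)C(=C)O[Si](C)(C)C | intermediate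
7 | (1E,5S,6Z)-7-iodo-1-methoxy-2,6-dimethyl-5-(trimethylsilyloxy)hepta-1,6-dien-3-one | I/C=C(/C)[C@@H](O[Si](C)(C)C)CC(=O)/C(C)=C/OC | intermediate
8 | (S)-2-[(Z)-1-iodoprop-1-en-2-yl]-5-methyl-2,3-dihydro-4H-pyran-4-one | I/C=C(/C)[C@@H]1CC(=O)C(C)=CO1 | intermediate
9 | (2S,4S)-2-[(Z)-1-iodoprop-1-en-2-yl]-5-methyl-3,4-dihydro-2H-pyran-4-ol | I/C=C(/C)[C@@H]1C[C@H](O)C(C)=CO1 | intermediate
10 | (2S,4S)-4-(tert-butyldimethylsilyloxy)-2-[(Z)-1-iodoprop-1-en-2-yl]-5-methyl-3,4-dihydro-2H-pyran | I/C=C(/C)[C@@H]1C[C@H](O[Si](C)(C)C(C)(C)C)C(C)=CO1 | intermediate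
11 | adduct of 10 with PhI(OH)OTs: 2-hydroxytetrahydropyran carrying methyl and phenyl(tosyloxy)iodanyl on C10 (C–I equatorial, trans to 1-OTBS; C9 anomers) | I/C=C(/C)[C@@H]1C[C@H](O[Si](C)(C)C(C)(C)C)[C@](C)(C(O)O1)I(c1ccccc1)OS(=O)(=O)c1ccc(C)cc1 | intermediate
12 | (2S,3S,5S)-3-(tert-butyldimethylsilyloxy)-5-[(Z)-1-iodoprop-1-en-2-yl]-2-methyltetrahydrofuran-2-carbaldehyde | I/C=C(/C)[C@@H]1C[C@H](O[Si](C)(C)C(C)(C)C)[C@@](C)(C=O)O1 | intermediate
13 | 2-(2-methoxyethenyl) analogue of 12 (E/Z enol ether mixture) | I/C=C(/C)[C@@H]1C[C@H](O[Si](C)(C)C(C)(C)C)[C@@](C)(C=COC)O1 | intermediate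
14 | 2-{(2R,3S,5S)-3-(tert-butyldimethylsilyloxy)-5-[(Z)-1-iodoprop-1-en-2-yl]-2-methyltetrahydrofuran-2-yl}acetaldehyde | I/C=C(/C)[C@@H]1C[C@H](O[Si](C)(C)C(C)(C)C)[C@@](C)(CC=O)O1 | intermediate
15 | methyl 4-oxobutanoate | COC(=O)CCC=O | starting material
16 | methyl (3R,4R)-3-formyl-4-hydroxy-5-{tetrahydrofuranyl as in 14}pentanoate | I/C=C(/C)[C@@H]1C[C@H](O[Si](C)(C)C(C)(C)C)[C@@](C)(C[C@@H](O)[C@@H](CC(=O)OC)C=O)O1 | intermediate
17 | methyl (3R,4R)-3-formyl-4-(triethylsilyloxy)-5-{tetrahydrofuranyl as in 14}pentanoate | I/C=C(/C)[C@@H]1C[C@H](O[Si](C)(C)C(C)(C)C)[C@@](C)(C[C@@H](O[Si](CC)(CC)CC)[C@@H](CC(=O)OC)C=O)O1 | intermediate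
18 | ring A/B bicyclic allylic alcohol, 6-OH epimers, 4Z, 1-OTBS, 8-OTES, CH2CO2Me on C7 | OC1/C=C(/C)[C@@H]2C[C@H](O[Si](C)(C)C(C)(C)C)[C@@](C)(C[C@@H](O[Si](CC)(CC)CC)[C@H]1CC(=O)OC)O2 | intermediate
19 | ring A/B bicyclic Z-enone (C6 ketone) | O=C1/C=C(/C)[C@@H]2C[C@H](O[Si](C)(C)C(C)(C)C)[C@@](C)(C[C@@H](O[Si](CC)(CC)CC)[C@H]1CC(=O)OC)O2 | intermediate
20 | (6S)-hydroxy ester | O[C@H]1/C=C(/C)[C@@H]2C[C@H](O[Si](C)(C)C(C)(C)C)[C@@](C)(C[C@@H](O[Si](CC)(CC)CC)[C@H]1CC(=O)OC)O2 | intermediate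
21 | tricyclic cis-fused 6,12-olide, C11 = CH2, 1-OTBS, 8-OTES | C1C(=O)O[C@H]2/C=C(/C)[C@@H]3C[C@H](O[Si](C)(C)C(C)(C)C)[C@@](C)(C[C@@H](O[Si](CC)(CC)CC)[C@@H]12)O3 | intermediate
22 | 11-(dimethylaminomethyl) lactone (C11 epimers) | CN(C)CC1C(=O)O[C@H]2/C=C(/C)[C@@H]3C[C@H](O[Si](C)(C)C(C)(C)C)[C@@](C)(C[C@@H](O[Si](CC)(CC)CC)[C@@H]12)O3 | intermediate
23 | 11-(trimethylammoniomethyl) lactone iodide | C[N+](C)(C)CC1C(=O)O[C@H]2/C=C(/C)[C@@H]3C[C@H](O[Si](C)(C)C(C)(C)C)[C@@](C)(C[C@@H](O[Si](CC)(CC)CC)[C@@H]12)O3.[I-] | intermediate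
24 | α-methylene lactone, 1-OTBS, 8-OTES | C=C1C(=O)O[C@H]2/C=C(/C)[C@@H]3C[C@H](O[Si](C)(C)C(C)(C)C)[C@@](C)(C[C@@H](O[Si](CC)(CC)CC)[C@@H]12)O3 | intermediate
25 | α-methylene lactone, 1-OTBS, 8-OH | C=C1C(=O)O[C@H]2/C=C(/C)[C@@H]3C[C@H](O[Si](C)(C)C(C)(C)C)[C@@](C)(C[C@@H](O)[C@@H]12)O3 | intermediate
26 | angelic acid, (Z)-2-methylbut-2-enoic acid | OC(=O)/C(C)=C\C | starting material
27 | angelic 2,4,6-trichlorobenzoic anhydride | O=C(OC(=O)/C(C)=C\C)c1c(Cl)cc(Cl)cc1Cl | intermediate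
28 | 1-O-TBS ether of the target | C=C1C(=O)O[C@H]2/C=C(/C)[C@@H]3C[C@H](O[Si](C)(C)C(C)(C)C)[C@@](C)(C[C@@H](OC(=O)/C(C)=C\C)[C@@H]12)O3 | intermediate
29 | CNP0213894.2, (1S,3S,4Z,6S,7R,8R,10R)-8-angeloyloxy-3,10-epoxy-1-hydroxygermacra-4,11(13)-dien-6,12-olide | C=C1C(=O)O[C@H]2/C=C(/C)[C@@H]3C[C@H](O)[C@@](C)(C[C@@H](OC(=O)/C(C)=C\C)[C@@H]12)O3 | target

## Step count and risks

Total steps: 16. Longest linear sequence: 15 (steps 1, 2 and 4–16; step 3 is a side branch).

**Step 7 (the new ring contraction).**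
- Risk: the tertiary C10–I bond may solvolyse or eliminate before the oxygen shift.
- Path: the fallback sets out from 4 and comes back at 12, using known chemistry only.
- A boron aldol of 3-methylbut-3-en-2-one [(+)-Ipc2BCl, Et3N, Et2O; then 4, −78 °C] gives (5S,6Z)-5-hydroxy-7-iodo-2,6-dimethylhepta-1,6-dien-3-one F1.
- Hydroxyl-directed anti reduction with Me4NBH(OAc)3 (MeCN/AcOH, −30 °C) gives (3S,5S,6Z)-7-iodo-2,6-dimethylhepta-1,6-diene-3,5-diol F2.
- Aerobic Mukaiyama oxidative cyclisation [Co(modp)2, modp = 1-morpholinocarbamoyl-4,4-dimethyl-1,3-pentanedionate, O2, t-BuOOH, i-PrOH, 55 °C] is known to turn pent-4-en-1-ols into 2,5-trans tetrahydrofurans. It closes O3 onto C10 and gives (2R,3S,5S)-2-(hydroxymethyl)-5-[(Z)-1-iodoprop-1-en-2-yl]-2-methyltetrahydrofuran-3-ol F3.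
- TEMPO/PhI(OAc)2 oxidises only the primary alcohol and gives (2S,3S,5S)-3-hydroxy-5-[(Z)-1-iodoprop-1-en-2-yl]-2-methyltetrahydrofuran-2-carbaldehyde F4.
- TBSOTf/2,6-lutidine then gives 12.

**Step 9 (cross-aldol).**
- Risk: donor self-aldol, or amine-induced β-elimination that opens ring A.
- Path: the fallback sets out from 14 and comes back at 17.
- Cross-metathesis of methyl but-3-enoate with allylboronic acid pinacol ester (second-generation Grubbs catalyst, CH2Cl2, 40 °C) gives methyl (E)-5-(4,4,5,5-tetramethyl-1,3,2-dioxaborolan-2-yl)pent-3-enoate F5.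
- Allylboration of 14, catalysed by TRIP phosphoric acid of the matching antipode, runs through the closed chair of the E-boronate. It gives the anti homoallylic alcohol methyl (3S)-3-{(1R)-1-hydroxy-2-[tetrahydrofuranyl as in 14]ethyl}pent-4-enoate F6.
- TESCl/imidazole gives its triethylsilyl ether F7.
- Ozonolysis of the only electron-rich monosubstituted alkene (O3, CH2Cl2, −78 °C; PPh3) gives 17.

**Step 10 (closure of the strained trans-bridged ring B).**
- Risk: ring strain may stop the closure.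
- Path: the fallback sets out from 17 and comes back at 18.
- Hydrodeiodination [Pd(PPh3)4, Bu3SnH, THF] gives the isopropenyl aldehyde methyl (3R,4R)-3-formyl-5-[(2R,3S,5S)-3-(tert-butyldimethylsilyloxy)-2-methyl-5-(prop-1-en-2-yl)tetrahydrofuran-2-yl]-4-(triethylsilyloxy)pentanoate F8.
- CH2=CHMgBr (THF, −78 °C) adds to the aldehyde only and gives the C6 vinyl carbinol F9. Both epimers are usable.
- Ring-closing metathesis (second-generation Hoveyda–Grubbs catalyst, toluene, 80 °C, 1 mM) forms C4=C5, with the ring size enforcing Z, and gives 18.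

Further compounds
F1 | step 7 | (5S,6Z)-5-hydroxy-7-iodo-2,6-dimethylhepta-1,6-dien-3-one | I/C=C(/C)[C@@H](O)CC(=O)C(C)=C
F2 | step 7 | (3S,5S,6Z)-7-iodo-2,6-dimethylhepta-1,6-diene-3,5-diol | I/C=C(/C)[C@@H](O)C[C@H](O)C(C)=C
F3 | step 7 | (2R,3S,5S)-2-(hydroxymethyl)-5-[(Z)-1-iodoprop-1-en-2-yl]-2-methyltetrahydrofuran-3-ol | I/C=C(/C)[C@@H]1C[C@H](O)[C@@](C)(CO)O1
F4 | step 7 | (2S,3S,5S)-3-hydroxy-5-[(Z)-1-iodoprop-1-en-2-yl]-2-methyltetrahydrofuran-2-carbaldehyde | I/C=C(/C)[C@@H]1C[C@H](O)[C@@](C)(C=O)O1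
F5 | step 9 | methyl (E)-5-(4,4,5,5-tetramethyl-1,3,2-dioxaborolan-2-yl)pent-3-enoate | COC(=O)C/C=C/CB1OC(C)(C)C(C)(C)O1
F6 | step 9 | methyl (3S)-3-{(1R)-1-hydroxy-2-[tetrahydrofuranyl as in 14]ethyl}pent-4-enoate | I/C=C(/C)[C@@H]1C[C@H](O[Si](C)(C)C(C)(C)C)[C@@](C)(C[C@@H](O)[C@@H](CC(=O)OC)C=C)O1
F7 | step 9 | triethylsilyl ether of F6 | I/C=C(/C)[C@@H]1C[C@H](O[Si](C)(C)C(C)(C)C)[C@@](C)(C[C@@H](O[Si](CC)(CC)CC)[C@@H](CC(=O)OC)C=C)O1
F8 | step 10 | methyl (3R,4R)-3-formyl-5-[(2R,3S,5S)-3-(tert-butyldimethylsilyloxy)-2-methyl-5-(prop-1-en-2-yl)tetrahydrofuran-2-yl]-4-(triethylsilyloxy)pentanoate | C=C(C)[C@@H]1C[C@H](O[Si](C)(C)C(C)(C)C)[C@@](C)(C[C@@H](O[Si](CC)(CC)CC)[C@@H](CC(=O)OC)C=O)O1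
F9 | step 10 | C6 vinyl carbinol from F8 (C6 epimers) | C=C(C)[C@@H]1C[C@H](O[Si](C)(C)C(C)(C)C)[C@@](C)(C[C@@H](O[Si](CC)(CC)CC)[C@@H](CC(=O)OC)C(O)C=C)O1
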